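The starting complex left at the amber run's last reading, 45.5 %, told me little until I asked where the rest had gone, since what was spent had taken one of two roads: with incoming ligand towards the exchanged complexes, or with leaving ligand into side product.

| setting | amber | blue | Saturday's | Monday's |
|---|---|---|---|---|
| starting complex | 0.050 M | 0.050 M | 0.050 M | 0.050 M |
| incoming ligand | 0.066 M | 0.27 M | 0.0600 M | 0.180 M |
| leaving ligand | 0.10 M | 0.10 M | 0.100 M | 0.100 M |
| remark | run made earlier | run made earlier |  |  |
| time |  |  | 1.0 h | 1.0 h |

| run | time / min | complex with one exchanged / % | complex with two exchanged / % | side product / % | starting complex / % |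
|---|---|---|---|---|---|
| amber | 4.00 | 4.6 | 0.7 | 5.2 | 89.9 |
| amber | 10.0 | 8.5 | 2.4 | 12.4 | 76.4 |
| amber | 20.0 | 11.4 | 6.6 | 22.0 | 58.6 |
| amber | 30.0 | 12.3 | 12.3 | 30.1 | 45.5 |
| blue | 4.00 | 12.5 | 6.4 | 5.0 | 75.3 |
| blue | 10.0 | 14.9 | 23.8 | 11.2 | 50.9 |
| blue | 20.0 | 9.6 | 44.9 | 18.2 | 26.2 |
| blue | 30.0 | 5.4 | 57.8 | 22.5 | 14.1 |

(scatter of a reading: 0.3 percentage points)

1. which of these there is most of at the end, counted by the starting complex in it, Saturday's (starting complex / complex with two exchanged / side product / complex with one exchanged)
2. which of these there is most of at the end, counted by the starting complex in it, Monday's (starting complex / complex with two exchanged / side product / complex with one exchanged)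
3. how much there is at the end of the one of these that leads, in percent of the starting complex charged: Saturday's
4. how much there is at the end of the one of these that leads, in percent of the starting complex charged: Monday's

At the first readings, side product over the two exchanged complexes together, multiplied by incoming over leaving ligand, came to 0.648 in the amber run and 0.714 in the blue run, which I counted as close, given a scatter of 0.3 percentage points on a side product of 5.0 %. I took their mean, 0.681, as the selectivity factor, the readiness of starting complex to take leaving ligand rather than incoming ligand at equal amounts. Multiplied by leaving over incoming ligand as charged, it gives a branching number: side product formed per starting complex exchanged. Saturday's number was 1.13, above one, so I expected side product to lead there; Monday's was 0.378, below one, so I expected the complex with two exchanged to lead there.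

Was one number enough? In the blue run, side product's share of what was spent rose from 0.209 to 0.263 between first and last reading, so the number drifts. Monday's opening share, 0.274, scaled by that rise, became 0.344, still less than the remaining 0.656, and the leaders stood. I reckoned leaders, not amounts. The forecast, grounded in “The runs fit the three proposed steps”, named side product at 46 % for Saturday's and complex with two exchanged at 57 % for Monday's.

The flask gave side product at 45.4 % on Saturday's and complex with two exchanged at 57.8 % on Monday's.

    starting complex + incoming ligand → leaving ligand + complex with one exchanged (k = 0.00340 L mol⁻¹ s⁻¹)
    leaving ligand + starting complex → side product (k = 0.00240 L mol⁻¹ s⁻¹)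
    complex with one exchanged + incoming ligand → leaving ligand + complex with two exchanged (k = 0.0130 L mol⁻¹ s⁻¹)

With 5.94 % of the starting complex left at Monday's end, side product held a share of 0.356 of the remainder, against my drifted 0.344. A further flask, like Saturday's but charged with 0.24 M of incoming ligand, has a branching number of 0.284, below one, and it ended with side product at 28.7 % and the complex with two exchanged ahead at 67.1 %.

The readings stem from a simulated flask with made-up constants, and the scatter is random.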